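**Retrosynthetic overview**
- The target comes from a bis-silyl ether by desilylation; its 1,1-disubstituted alkene comes from methylenation of a ketone, itself from oxidation and deallylative decarboxylation of a β-hydroxy allyl ester.
- Key C–C disconnection (C2'–C3' of the side chain): intermolecular aldol between an α-silyloxy ring aldehyde and the lithium enolate of the side-chain allyl ester; the ester carbon is later lost as CO2.
- Ring aldehyde: the trans-bromochloride is installed by a stereospecific bromonium relay (OH-directed epoxide, trans-diaxial bromohydrin, triflate, bromonium, chloride). The C1 carbinol comes from Sharpless epoxidation and hydride opening of a Birch-derived dienylmethanol.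
- Side-chain ester: asymmetric allylboration of methacrolein, silylation, hydroboration, oxidation, allyl ester formation.
- Ring order: the single carbocycle is never constructed; it is carried over from the benzene ring of 4-methylbenzyl alcohol. Only transient three-membered rings are made and opened.

Assumption: reagents, catalysts and chiral controllers are not numbered; "up/cis" on the ring refers to the face of the C1 oxygen. The route is a proposal that has not been run, and selectivities quoted are expectations from analogous substrates.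

**Step 1**
Reactants: 1 4-methylbenzyl alcohol
Product: 2 (4-methylcyclohexa-1,4-dien-1-yl)methanol
Conditions: Li, t-BuOH, NH3(l)/THF, −78 → −33 °C
Reagents that add atoms: none
Why: Birch reduction; the lithium alkoxide formed first resists benzylic C–O cleavage and the 1,4-dialkylarene is protonated at unsubstituted carbons, giving the 1,4-diene with both alkyl groups on sp2 carbons.

**Step 2**
Reactants: 2 (4-methylcyclohexa-1,4-dien-1-yl)methanol
Product: 3 [(1S,6S)-4-methyl-7-oxabicyclo[4.1.0]hept-3-en-1-yl]methanol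
Conditions: Ti(OiPr)4 (10 mol %), L-(+)-diethyl tartrate (12 mol %), t-BuOOH, 4 Å sieves, CH2Cl2, −20 °C
Reagents that add atoms: tert-butyl hydroperoxide CC(C)(C)OO
Why: Sharpless asymmetric epoxidation; only the allylic-alcohol alkene reacts and the L-(+)-tartrate catalyst delivers oxygen to the face that gives the (S,S)-epoxy alcohol (about 93% ee expected for cyclohexenylmethanols), which fixes the future C1 oxygen stereocentre.

**Step 3**
Reactants: 3 [(1S,6S)-4-methyl-7-oxabicyclo[4.1.0]hept-3-en-1-yl]methanol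
Product: 4 (1S)-1-(hydroxymethyl)-4-methylcyclohex-3-en-1-ol
Conditions: LiAlH4, THF, 0 °C → rt; aqueous NaOH work-up
Reagents that add atoms: none
Why: SN2 hydride opening of the epoxide at its only accessible (secondary) carbon leaves the C–O bond at the quaternary carbon intact, so C1 keeps the configuration set in step 2.

**Step 4**
Reactants: 4 (1S)-1-(hydroxymethyl)-4-methylcyclohex-3-en-1-ol
Product: 5 [(1S)-1-hydroxy-4-methylcyclohex-3-en-1-yl]methyl 2,2-dimethylpropanoate
Conditions: t-BuCOCl, pyridine, CH2Cl2, 0 °C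
Reagents that add atoms: pivaloyl chloride CC(C)(C)C(Cl)=O
Why: Selective acylation of the primary over the hindered tertiary alcohol; no stereocentre is touched.

**Step 5**
Reactants: 5 [(1S)-1-hydroxy-4-methylcyclohex-3-en-1-yl]methyl 2,2-dimethylpropanoate
Product: 6 [(1S,3S,6R)-3-hydroxy-6-methyl-7-oxabicyclo[4.1.0]heptan-3-yl]methyl 2,2-dimethylpropanoate
Conditions: VO(acac)2 (3 mol %), t-BuOOH, CH2Cl2, 0 °C → rt
Reagents that add atoms: tert-butyl hydroperoxide CC(C)(C)OO
Why: Hydroxyl-directed epoxidation; the pseudo-axial tertiary homoallylic OH binds vanadium and delivers oxygen to its own face (as with terpinen-4-ol), giving the epoxide cis to the OH.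

**Step 6**
Reactants: 6 [(1S,3S,6R)-3-hydroxy-6-methyl-7-oxabicyclo[4.1.0]heptan-3-yl]methyl 2,2-dimethylpropanoate
Product: 7 [(1S,3S,6R)-6-methyl-3-(triethylsilyloxy)-7-oxabicyclo[4.1.0]heptan-3-yl]methyl 2,2-dimethylpropanoate
Conditions: Et3SiOTf, 2,6-lutidine, CH2Cl2, −78 °C
Reagents that add atoms: triethylsilyl triflate CC[Si](CC)(CC)OS(=O)(=O)C(F)(F)F
Why: Silylation of the tertiary alcohol at −78 °C outpaces epoxide activation and caps the oxygen so it cannot capture the bromonium ion in step 8.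

**Step 7**
Reactants: 7 [(1S,3S,6R)-6-methyl-3-(triethylsilyloxy)-7-oxabicyclo[4.1.0]heptan-3-yl]methyl 2,2-dimethylpropanoate
Product: 8 [(1S,3S,4S)-4-bromo-3-hydroxy-4-methyl-1-(triethylsilyloxy)cyclohexyl]methyl 2,2-dimethylpropanoate
Conditions: LiBr, AcOH, THF, 0 °C → rt
Reagents that add atoms: lithium bromide [Li+].[Br-]
Why: Acid-assisted epoxide opening by bromide with inversion at the tertiary carbon, which is also the trans-diaxial (Fürst–Plattner) mode of the chair with CH2OPiv equatorial, gives the trans-diaxial bromohydrin (Br anti to the C1 oxygen).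

**Step 8**
Reactants: 8 [(1S,3S,4S)-4-bromo-3-hydroxy-4-methyl-1-(triethylsilyloxy)cyclohexyl]methyl 2,2-dimethylpropanoate
Product: 11 [(1S,3R,4R)-3-bromo-4-chloro-4-methyl-1-(triethylsilyloxy)cyclohexyl]methyl 2,2-dimethylpropanoate, via secondary triflate 9 (not isolated), via bromonium triflate 10 (not isolated)
Conditions: Tf2O, 2,6-di-tert-butyl-4-methylpyridine, CH2Cl2, −78 °C; then n-Bu4NCl, −78 → 0 °C
Reagents that add atoms: tetrabutylammonium chloride CCCC[N+](CCCC)(CCCC)CCCC.[Cl-]
Why: Neighbouring-group participation; the axial triflate ionises with help from the antiperiplanar bromine to give one bridged bromonium ion on the face anti to OSiEt3, which chloride opens at the tertiary carbon (Markovnikov, inversion), so Br migrates to C3 and Cl enters C4 cis to the C1 oxygen and trans to Br.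

**Step 9**
Reactants: 11 [(1S,3R,4R)-3-bromo-4-chloro-4-methyl-1-(triethylsilyloxy)cyclohexyl]methyl 2,2-dimethylpropanoate
Product: 12 [(1S,3R,4R)-3-bromo-4-chloro-4-methyl-1-(triethylsilyloxy)cyclohexyl]methanol
Conditions: iBu2AlH, CH2Cl2, −78 °C; aqueous KNaC4H4O6 (potassium sodium tartrate) work-up
Reagents that add atoms: none
Why: Reductive ester cleavage at −78 °C; the alkyl halides and the tertiary silyl ether are inert to the aluminium hydride.

**Step 10**
Reactants: 12 [(1S,3R,4R)-3-bromo-4-chloro-4-methyl-1-(triethylsilyloxy)cyclohexyl]methanol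
Product: 13 (1S,3R,4R)-3-bromo-4-chloro-4-methyl-1-(triethylsilyloxy)cyclohexane-1-carbaldehyde
Conditions: Dess–Martin periodinane, CH2Cl2, 0 °C → rt
Reagents that add atoms: none
Why: Dess–Martin oxidation gives the non-enolisable aldehyde under non-basic conditions that spare the halides.

**Step 11**
Reactants: 14 methacrolein
Product: 16 (3R)-2-methylhexa-1,5-dien-3-ol, via borinate ester 15 (not isolated)
Conditions: B-allyldiisopinocampheylborane from (−)-α-pinene (1 M in pentane), Et2O, −78 °C; then NaOH, H2O2, 0 °C → rt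
Reagents that add atoms: B-allyldiisopinocampheylborane derived from (−)-α-pinene, each Ipc = (1S,2R,3S,5S) C=CCB([C@H]1C[C@H]2C[C@@H]([C@@H]1C)C2(C)C)[C@H]1C[C@H]2C[C@@H]([C@@H]1C)C2(C)C
Why: Brown asymmetric allylboration (carbonyl allylation) through a chair Zimmerman–Traxler transition state; this reagent, the antipode of the one that gives (S)-1-phenylbut-3-en-1-ol from benzaldehyde, attacks the re face and gives the (R)-alcohol (about 90–95% ee expected).

**Step 12**
Reactants: 16 (3R)-2-methylhexa-1,5-dien-3-ol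
Product: 17 tert-butyldimethyl{[(3R)-2-methylhexa-1,5-dien-3-yl]oxy}silane
Conditions: t-BuMe2SiCl, imidazole, DMF, rt
Reagents that add atoms: tert-butyldimethylsilyl chloride CC(C)(C)[Si](C)(C)Cl
Why: Standard silylation of the secondary allylic alcohol; the stereocentre is not involved.

**Step 13**
Reactants: 17 tert-butyldimethyl{[(3R)-2-methylhexa-1,5-dien-3-yl]oxy}silane
Product: 19 (4R)-4-(tert-butyldimethylsilyloxy)-5-methylhex-5-en-1-ol, via trialkylborane 18 (not isolated)
Conditions: (Me2CHCHMe)2BH (disiamylborane, made beforehand from BH3·THF and 2-methylbut-2-ene at 0 °C), THF, 0 °C → rt; then NaOH, H2O2, 0 °C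
Reagents that add atoms: hydrogen peroxide OO
Why: Hydroboration–oxidation; the bulky dialkylborane adds anti-Markovnikov to the unhindered monosubstituted alkene far faster than to the 1,1-disubstituted alkene, which is further shielded by the adjacent silyloxy-bearing carbon.

**Step 14**
Reactants: 19 (4R)-4-(tert-butyldimethylsilyloxy)-5-methylhex-5-en-1-ol
Product: 21 (4R)-4-(tert-butyldimethylsilyloxy)-5-methylhex-5-enoic acid, via aldehyde 20 (not isolated)
Conditions: TEMPO (20 mol %), PhI(OAc)2, MeCN/H2O, rt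
Reagents that add atoms: water O
Why: Oxoammonium (TEMPO) oxidation takes the primary alcohol through the aldehyde hydrate to the acid without touching the alkene or the silyl ether.

**Step 15**
Reactants: 21 (4R)-4-(tert-butyldimethylsilyloxy)-5-methylhex-5-enoic acid
Product: 22 prop-2-en-1-yl (4R)-4-(tert-butyldimethylsilyloxy)-5-methylhex-5-enoate
Conditions: allyl bromide, K2CO3, DMF, rt
Reagents that add atoms: allyl bromide C=CCBr
Why: SN2 O-alkylation of the carboxylate gives the allyl ester needed for the later neutral decarboxylation.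

**Step 16**
Reactants: 22 prop-2-en-1-yl (4R)-4-(tert-butyldimethylsilyloxy)-5-methylhex-5-enoate; 13 (1S,3R,4R)-3-bromo-4-chloro-4-methyl-1-(triethylsilyloxy)cyclohexane-1-carbaldehyde
Product: 24 prop-2-en-1-yl (4R)-2-{[(1S,3R,4R)-3-bromo-4-chloro-4-methyl-1-(triethylsilyloxy)cyclohexyl](hydroxy)methyl}-4-(tert-butyldimethylsilyloxy)-5-methylhex-5-enoate (diastereomer mixture at the two new centres), via lithium enolate 23 (not isolated)
Conditions: LiN(iPr)2, THF, −78 °C, 22; then 13, −78 °C; NH4Cl quench at −78 °C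
Reagents that add atoms: none
Why: Intermolecular aldol addition of the lithium ester enolate to the non-enolisable aldehyde joins the two fragments at C2'–C3'; both new stereocentres are erased in steps 17 and 18, so their configuration does not matter.

**Step 17**
Reactants: 24 prop-2-en-1-yl (4R)-2-{[(1S,3R,4R)-3-bromo-4-chloro-4-methyl-1-(triethylsilyloxy)cyclohexyl](hydroxy)methyl}-4-(tert-butyldimethylsilyloxy)-5-methylhex-5-enoate
Product: 25 prop-2-en-1-yl (4R)-2-{[(1S,3R,4R)-3-bromo-4-chloro-4-methyl-1-(triethylsilyloxy)cyclohexyl]carbonyl}-4-(tert-butyldimethylsilyloxy)-5-methylhex-5-enoate (epimers at C2)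
Conditions: Dess–Martin periodinane, CH2Cl2, rt
Reagents that add atoms: none
Why: Dess–Martin oxidation of the β-hydroxy ester to the β-keto ester under neutral conditions removes the carbinol stereocentre.

**Step 18**
Reactants: 25 prop-2-en-1-yl (4R)-2-{[(1S,3R,4R)-3-bromo-4-chloro-4-methyl-1-(triethylsilyloxy)cyclohexyl]carbonyl}-4-(tert-butyldimethylsilyloxy)-5-methylhex-5-enoate
Product: 27 (4R)-1-[(1S,3R,4R)-3-bromo-4-chloro-4-methyl-1-(triethylsilyloxy)cyclohexyl]-4-(tert-butyldimethylsilyloxy)-5-methylhex-5-en-1-one, via β-keto acid 26 (not isolated)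
Conditions: Pd(PPh3)4 (5 mol %), morpholine, THF, rt
Reagents that add atoms: none
Why: Tsuji–Trost deallylation; zerovalent palladium ionises the allyl ester, morpholine traps the π-allyl group and the β-keto acid loses CO2 at room temperature, erasing the α-stereocentre without base or heat.

**Step 19**
Reactants: 27 (4R)-1-[(1S,3R,4R)-3-bromo-4-chloro-4-methyl-1-(triethylsilyloxy)cyclohexyl]-4-(tert-butyldimethylsilyloxy)-5-methylhex-5-en-1-one
Product: 28 {[(1S,3R,4R)-3-bromo-4-chloro-1-[(5R)-5-(tert-butyldimethylsilyloxy)-6-methylhepta-1,6-dien-2-yl]-4-methylcyclohexyl]oxy}triethylsilane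
Conditions: Cp2Ti(μ-Cl)(μ-CH2)AlMe2 (Tebbe reagent), pyridine (cat.), THF/toluene, −40 → 0 °C
Reagents that add atoms: Tebbe reagent Cp2Ti(μ-Cl)(μ-CH2)AlMe2 C[Al-]1(C)C[Ti]([Cl+]1)(C1C=CC=C1)C1C=CC=C1
Why: Tebbe methylenation; the titanium methylidene converts hindered, enolisable ketones into 1,1-disubstituted alkenes without basic conditions, so the halides and the α-CH2 are safe.

**Step 20**
Reactants: 28 {[(1S,3R,4R)-3-bromo-4-chloro-1-[(5R)-5-(tert-butyldimethylsilyloxy)-6-methylhepta-1,6-dien-2-yl]-4-methylcyclohexyl]oxy}triethylsilane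
Product: 29 (1S,3R,4R)-3-bromo-4-chloro-1-[(5R)-5-hydroxy-6-methylhepta-1,6-dien-2-yl]-4-methylcyclohexan-1-ol
Conditions: HF·pyridine, pyridine, THF, 0 °C → rt
Reagents that add atoms: none
Why: Fluoride-driven cleavage of both silyl ethers (Si–F bond formation) under buffered conditions tolerated by the tertiary chloride, the secondary bromide and both allylic alcohols; no stereocentre is touched.

**Compound list**
1 | 4-methylbenzyl alcohol | Cc1ccc(CO)cc1 | starting material
2 | (4-methylcyclohexa-1,4-dien-1-yl)methanol | CC1=CCC(CO)=CC1 | intermediate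
3 | [(1S,6S)-4-methyl-7-oxabicyclo[4.1.0]hept-3-en-1-yl]methanol | OC[C@@]12CC=C(C)C[C@@H]1O2 | intermediate
4 | (1S)-1-(hydroxymethyl)-4-methylcyclohex-3-en-1-ol | OC[C@]1(O)CCC(C)=CC1 | intermediate
5 | [(1S)-1-hydroxy-4-methylcyclohex-3-en-1-yl]methyl 2,2-dimethylpropanoate | CC(C)(C)C(=O)OC[C@]1(O)CCC(C)=CC1 | intermediate
6 | [(1S,3S,6R)-3-hydroxy-6-methyl-7-oxabicyclo[4.1.0]heptan-3-yl]methyl 2,2-dimethylpropanoate | CC(C)(C)C(=O)OC[C@]1(O)CC[C@@]2(C)O[C@H]2C1 | intermediate
7 | [(1S,3S,6R)-6-methyl-3-(triethylsilyloxy)-7-oxabicyclo[4.1.0]heptan-3-yl]methyl 2,2-dimethylpropanoate | CC(C)(C)C(=O)OC[C@]1(O[Si](CC)(CC)CC)CC[C@@]2(C)O[C@H]2C1 | intermediate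
8 | [(1S,3S,4S)-4-bromo-3-hydroxy-4-methyl-1-(triethylsilyloxy)cyclohexyl]methyl 2,2-dimethylpropanoate | CC(C)(C)C(=O)OC[C@]1(O[Si](CC)(CC)CC)CC[C@](C)(Br)[C@@H](O)C1 | intermediate
9 | [(1S,3S,4S)-4-bromo-4-methyl-1-(triethylsilyloxy)-3-(trifluoromethylsulfonyloxy)cyclohexyl]methyl 2,2-dimethylpropanoate | CC(C)(C)C(=O)OC[C@]1(O[Si](CC)(CC)CC)CC[C@](C)(Br)[C@@H](OS(=O)(=O)C(F)(F)F)C1 | intermediate
10 | bridged bromonium ion of 9 (7-bromoniabicyclo[4.1.0]heptane, Br on the face anti to OSiEt3) as its triflate | CC(C)(C)C(=O)OC[C@]1(O[Si](CC)(CC)CC)CC[C@]2(C)[Br+][C@@H]2C1.[O-]S(=O)(=O)C(F)(F)F | intermediate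
11 | [(1S,3R,4R)-3-bromo-4-chloro-4-methyl-1-(triethylsilyloxy)cyclohexyl]methyl 2,2-dimethylpropanoate | CC(C)(C)C(=O)OC[C@]1(O[Si](CC)(CC)CC)CC[C@@](C)(Cl)[C@H](Br)C1 | intermediate
12 | [(1S,3R,4R)-3-bromo-4-chloro-4-methyl-1-(triethylsilyloxy)cyclohexyl]methanol | OC[C@]1(O[Si](CC)(CC)CC)CC[C@@](C)(Cl)[C@H](Br)C1 | intermediate
13 | (1S,3R,4R)-3-bromo-4-chloro-4-methyl-1-(triethylsilyloxy)cyclohexane-1-carbaldehyde | O=C[C@]1(O[Si](CC)(CC)CC)CC[C@@](C)(Cl)[C@H](Br)C1 | intermediate
14 | methacrolein (2-methylprop-2-enal) | C=C(C)C=O | starting material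
15 | (3R)-2-methylhexa-1,5-dien-3-yl diisopinocampheylborinate | C=C(C)[C@@H](CC=C)OB([C@H]1C[C@H]2C[C@@H]([C@@H]1C)C2(C)C)[C@H]1C[C@H]2C[C@@H]([C@@H]1C)C2(C)C | intermediate
16 | (3R)-2-methylhexa-1,5-dien-3-ol | C=C(C)[C@H](O)CC=C | intermediate
17 | tert-butyldimethyl{[(3R)-2-methylhexa-1,5-dien-3-yl]oxy}silane | C=C(C)[C@H](O[Si](C)(C)C(C)(C)C)CC=C | intermediate
18 | [(4R)-4-(tert-butyldimethylsilyloxy)-5-methylhex-5-en-1-yl]bis(3-methylbutan-2-yl)borane | C=C(C)[C@H](O[Si](C)(C)C(C)(C)C)CCCB(C(C)C(C)C)C(C)C(C)C | intermediate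
19 | (4R)-4-(tert-butyldimethylsilyloxy)-5-methylhex-5-en-1-ol | C=C(C)[C@H](O[Si](C)(C)C(C)(C)C)CCCO | intermediate
20 | (4R)-4-(tert-butyldimethylsilyloxy)-5-methylhex-5-enal | C=C(C)[C@H](O[Si](C)(C)C(C)(C)C)CCC=O | intermediate
21 | (4R)-4-(tert-butyldimethylsilyloxy)-5-methylhex-5-enoic acid | C=C(C)[C@H](O[Si](C)(C)C(C)(C)C)CCC(=O)O | intermediate
22 | prop-2-en-1-yl (4R)-4-(tert-butyldimethylsilyloxy)-5-methylhex-5-enoate | C=C(C)[C@H](O[Si](C)(C)C(C)(C)C)CCC(=O)OCC=C | intermediate
23 | lithium enolate of 22 | C=C(C)[C@H](O[Si](C)(C)C(C)(C)C)CC=C(O[Li])OCC=C | intermediate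
24 | prop-2-en-1-yl (4R)-2-{[(1S,3R,4R)-3-bromo-4-chloro-4-methyl-1-(triethylsilyloxy)cyclohexyl](hydroxy)methyl}-4-(tert-butyldimethylsilyloxy)-5-methylhex-5-enoate | C=C(C)[C@H](O[Si](C)(C)C(C)(C)C)CC(C(=O)OCC=C)C(O)[C@]1(O[Si](CC)(CC)CC)CC[C@@](C)(Cl)[C@H](Br)C1 | intermediate
25 | prop-2-en-1-yl (4R)-2-{[(1S,3R,4R)-3-bromo-4-chloro-4-methyl-1-(triethylsilyloxy)cyclohexyl]carbonyl}-4-(tert-butyldimethylsilyloxy)-5-methylhex-5-enoate | C=C(C)[C@H](O[Si](C)(C)C(C)(C)C)CC(C(=O)OCC=C)C(=O)[C@]1(O[Si](CC)(CC)CC)CC[C@@](C)(Cl)[C@H](Br)C1 | intermediate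
26 | (4R)-2-{[(1S,3R,4R)-3-bromo-4-chloro-4-methyl-1-(triethylsilyloxy)cyclohexyl]carbonyl}-4-(tert-butyldimethylsilyloxy)-5-methylhex-5-enoic acid | C=C(C)[C@H](O[Si](C)(C)C(C)(C)C)CC(C(=O)O)C(=O)[C@]1(O[Si](CC)(CC)CC)CC[C@@](C)(Cl)[C@H](Br)C1 | intermediate
27 | (4R)-1-[(1S,3R,4R)-3-bromo-4-chloro-4-methyl-1-(triethylsilyloxy)cyclohexyl]-4-(tert-butyldimethylsilyloxy)-5-methylhex-5-en-1-one | C=C(C)[C@H](O[Si](C)(C)C(C)(C)C)CCC(=O)[C@]1(O[Si](CC)(CC)CC)CC[C@@](C)(Cl)[C@H](Br)C1 | intermediate
28 | {[(1S,3R,4R)-3-bromo-4-chloro-1-[(5R)-5-(tert-butyldimethylsilyloxy)-6-methylhepta-1,6-dien-2-yl]-4-methylcyclohexyl]oxy}triethylsilane | C=C(C)[C@H](O[Si](C)(C)C(C)(C)C)CCC(=C)[C@]1(O[Si](CC)(CC)CC)CC[C@@](C)(Cl)[C@H](Br)C1 | intermediate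
29 | (1S,3R,4R)-3-bromo-4-chloro-1-[(5R)-5-hydroxy-6-methylhepta-1,6-dien-2-yl]-4-methylcyclohexan-1-ol | C=C(C)[C@H](O)CCC(=C)[C@]1(O)CC[C@@](C)(Cl)[C@H](Br)C1 | target

**Totals**
Total step count: 20.
Longest linear sequence: 15 steps (steps 1–10, then 16–20, from 4-methylbenzyl alcohol); the side-chain branch is 5 steps (11–15) before the union.

**Three steps most likely to fail**

Step 8 (bromonium relay). The bromonium ion could lose a proton, lose Br+, or take chloride at C3 instead of C4. The fallback sets out from 5 and comes back at 11, bypassing steps 5–8. Treating 5 with NBS in CH2Cl2 at 0 °C causes bromoetherification, in which only the bromonium ion on the face anti to the tertiary OH can be captured across the ring, giving [(1S,3R,4R)-3-bromo-4-methyl-7-oxabicyclo[2.2.1]heptan-1-yl]methyl 2,2-dimethylpropanoate F1. BCl3 in CH2Cl2 at −78 °C then cleaves the strained tertiary C–O bond at the methyl-bearing bridgehead with assistance from the anti bromine and returns chloride with overall retention, giving [(1S,3R,4R)-3-bromo-4-chloro-1-hydroxy-4-methylcyclohexyl]methyl 2,2-dimethylpropanoate F2. Silylation with Et3SiOTf and 2,6-lutidine gives 11.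

Step 7 (regiochemistry of epoxide opening). Bromide may attack the secondary carbon, or the epoxide may rearrange. The fallback sets out from 7 and comes back at 11, replacing steps 7 and 8. The epoxide is opened deliberately at the secondary carbon with Li2NiBr4 in THF at 0 °C (SN2, inversion) to give [(1S,3R,4R)-3-bromo-4-hydroxy-4-methyl-1-(triethylsilyloxy)cyclohexyl]methyl 2,2-dimethylpropanoate F3. SOCl2 and pyridine in CH2Cl2 at −20 °C then ionise the tertiary alcohol through the same bromonium ion 10, and chloride enters C4 with net retention to give 11 directly.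

Step 19 (Tebbe methylenation of a hindered α-silyloxy ketone). The ketone may not react, or the Lewis-acidic aluminium may damage the tertiary chloride. The fallback sets out from 27 and comes back at the target 29, replacing steps 19 and 20. Me3SiCH2Li with CeCl3 in THF at −78 °C (non-basic organocerium 1,2-addition) gives the β-hydroxysilane (3R)-6-[(1S,3R,4R)-3-bromo-4-chloro-4-methyl-1-(triethylsilyloxy)cyclohexyl]-3-(tert-butyldimethylsilyloxy)-2-methyl-7-(trimethylsilyl)hept-1-en-6-ol F4. Aqueous HF in MeCN at 0 °C → rt then effects acid-promoted Peterson elimination and cleaves both silyl ethers in one operation, giving 29.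

**Further compounds**
F1 | step 8 | [(1S,3R,4R)-3-bromo-4-methyl-7-oxabicyclo[2.2.1]heptan-1-yl]methyl 2,2-dimethylpropanoate | CC(C)(C)C(=O)OC[C@@]12CC[C@@](C)(O1)[C@H](Br)C2
F2 | step 8 | [(1S,3R,4R)-3-bromo-4-chloro-1-hydroxy-4-methylcyclohexyl]methyl 2,2-dimethylpropanoate | CC(C)(C)C(=O)OC[C@]1(O)CC[C@@](C)(Cl)[C@H](Br)C1
F3 | step 7 | [(1S,3R,4R)-3-bromo-4-hydroxy-4-methyl-1-(triethylsilyloxy)cyclohexyl]methyl 2,2-dimethylpropanoate | CC(C)(C)C(=O)OC[C@]1(O[Si](CC)(CC)CC)CC[C@@](C)(O)[C@H](Br)C1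
F4 | step 19 | (3R)-6-[(1S,3R,4R)-3-bromo-4-chloro-4-methyl-1-(triethylsilyloxy)cyclohexyl]-3-(tert-butyldimethylsilyloxy)-2-methyl-7-(trimethylsilyl)hept-1-en-6-ol | C=C(C)[C@H](O[Si](C)(C)C(C)(C)C)CCC(O)(C[Si](C)(C)C)[C@]1(O[Si](CC)(CC)CC)CC[C@@](C)(Cl)[C@H](Br)C1
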